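**Strategy.** Everything rests on cutting C5–C6 and C10–C20: the cis one-carbon arms C6 (on C5) and C20 (on the quaternary spiro carbon C10) of ring A are read as the two halves of a cyclobutene. A [2+2] photocycloaddition of acetylene to a 2-carboalkoxy-4,4-dimethylcyclohexenone (ester carbon = C9, chiral 8-phenylmenthyl ester) forms both bonds, the quaternary C10 and the C5/C10 relationship in one operation; the cis ring fusion places C9 trans to C6. Ozonolysis later unveils C6 and C20 as CH2OH groups, which lactonisation onto C9 tells apart. Knoevenagel lactonisation, Diels–Alder (ring C) and palladium cycloalkenylation (ring D) complete the skeleton.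

Key step: step 4

Remark (locants): ring A = C1–C5 and C10, with C6 on C5; lactone = C10–C20–O–C7(=O)–C8–C9; ring C = C8, C9, C11–C14; ring D = C8, C14, C13, C16, C15, with C17 on C16.

Remark (assumption): whichever enantiomer of the auxiliary favours the (1S,6R) photoadduct is taken (the diastereomers being separable either way), and the C1 carbinol of 11–27 is drawn as expected for hydride attack anti to the angular ester, a centre that is erased in step 15.

Step 1
Reactants: 1 4,4-dimethylcyclohexanone; 2 dimethyl carbonate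
Product: 3 methyl 5,5-dimethyl-2-oxocyclohexane-1-carboxylate
Conditions: NaH, THF, reflux; AcOH quench
Reagents that add atoms: none
Why: Claisen-type C-acylation of the sodium enolate by the carbonate is driven by deprotonation of the β-keto ester formed, and the symmetric ketone allows only one regioisomer.

Step 2
Reactants: 3 methyl 5,5-dimethyl-2-oxocyclohexane-1-carboxylate; 4 8-phenylmenthol (the enantiomer that leads to the (1S,6R) adduct in step 4)
Product: 5 8-phenylmenthyl 5,5-dimethyl-2-oxocyclohexane-1-carboxylate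
Conditions: DMAP (cat.), toluene, reflux, 4 Å sieves (removal of MeOH)
Reagents that add atoms: none
Why: DMAP-catalysed transesterification of an enolisable β-keto ester (through its acylketene) exchanges methanol for the hindered secondary alcohol without touching the stereocentres of the auxiliary.

Step 3
Reactants: 5 8-phenylmenthyl 5,5-dimethyl-2-oxocyclohexane-1-carboxylate
Product: 8 8-phenylmenthyl 3,3-dimethyl-6-oxocyclohex-1-ene-1-carboxylate, via α-phenylselanyl keto ester 6 (not isolated), via selenoxide 7 (not isolated)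
Conditions: PhSeCl, pyridine, CH2Cl2, 0 °C; then 30% H2O2, 0 → 25 °C
Reagents that add atoms: none
Why: Reich selenenylation at the only doubly activated carbon followed by selenoxide syn-elimination, which can take a β-hydrogen only from the ring CH2 next to the CMe2 group, gives the enone ester.

Step 4
Reactants: 8 8-phenylmenthyl 3,3-dimethyl-6-oxocyclohex-1-ene-1-carboxylate; 9 acetylene
Product: 10 8-phenylmenthyl (1S,6R)-5,5-dimethyl-2-oxobicyclo[4.2.0]oct-7-ene-1-carboxylate
Conditions: hν (366 nm), acetylene stream, acetone/CH2Cl2, −70 °C, stopped before full conversion; chromatography of the diastereomers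
Reagents that add atoms: none
Why: Excitation gives the triplet enone ester, which bonds C5 to acetylene to form a 1,4-biradical (C10 radical stabilised by ketone and ester, vinyl radical at C20) that collapses after spin inversion; the closest known reaction type is the [2+2] photocycloaddition of 2-carboalkoxycyclohexenones to alkynes. The cyclobutene closes by coupling of the C10 radical with the C20 radical, a four-membered closure that is possible only cis on the six-membered ring. The relative configuration of C5 and C10 (C6 cis to C20, C9 trans to C6) is therefore fixed by ring strain, and the absolute configuration of both centres by the 8-phenylmenthyl ester, whose phenyl ring covers one face of the C5=C10 bond, the two diastereomeric adducts being separable. The step needs chemoselectivity for intermolecular addition over lumiketone rearrangement of the 4,4-dimethylenone and over a secondary 1,3-acyl shift of the β,γ-unsaturated ketone product; a high acetylene concentration at low temperature and irradiation only in the long-wavelength band of the conjugated chromophore should secure this. Regiochemistry does not arise because acetylene is symmetric, and C10 becomes quaternary without any enolate alkylation.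

Step 5
Reactants: 10 bicyclo[4.2.0]octenone ester
Product: 11 8-phenylmenthyl (1S,2R,6R)-2-hydroxy-5,5-dimethylbicyclo[4.2.0]oct-7-ene-1-carboxylate
Conditions: NaBH4, MeOH/THF, −20 °C
Reagents that add atoms: none
Why: Borohydride reduction of the ring ketone removes the 1,3-dicarbonyl relationship at C10 before ozonolysis (a C20 aldehyde beside ketone and ester would be deformylated), hydride arriving anti to the angular ester while the hindered ester is untouched.

Step 6
Reactants: 11 C1 alcohol
Product: 12 8-phenylmenthyl (1S,2R,6R)-2-(benzyloxy)-5,5-dimethylbicyclo[4.2.0]oct-7-ene-1-carboxylate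
Conditions: 2-benzyloxy-1-methylpyridinium triflate, MgO, PhCF3, 85 °C
Reagents that add atoms: 2-benzyloxy-1-methylpyridinium triflate, C[n+]1ccccc1OCc1ccccc1.[O-]S(=O)(=O)C(F)(F)F
Why: Neutral thermal benzyl transfer from the pyridinium salt etherifies the hindered β-hydroxy ester without the alkoxide that could trigger retro-aldol cleavage.

Step 7
Reactants: 12 C1 benzyl ether
Product: 15 trans-fused 7-(benzyloxy)-7a-(hydroxymethyl)-4,4-dimethylhexahydro-2-benzofuran-1(3H)-one, via ozonide 13 (not isolated), via C6/C20 diol ester 14 (not isolated)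
Conditions: O3, CH2Cl2, −78 °C; NaBH4, MeOH, −78 → 25 °C; CSA (cat.), toluene, 60 °C
Reagents that add atoms: ozone, [O-][O+]=O
Why: Ozonolysis of the strained cyclobutene with hydride reduction of the ozonide gives the C6/C20 diol, and only the C6 hydroxyl can lactonise onto the C9 ester (five-membered ring, whereas C20–OH would need a four-membered ring), which releases the auxiliary and differentiates the two arms without touching a stereocentre.

Step 8
Reactants: 15 γ-lactone alcohol
Product: 16 C20 triethylsilyl ether of the γ-lactone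
Conditions: Et3SiCl, imidazole, DMAP (cat.), DMF, 25 °C
Reagents that add atoms: chlorotriethylsilane, CC[Si](Cl)(CC)CC
Why: Silylation of the only free hydroxyl masks C20–OH with a labile group, so that the lactone opening that follows frees a single alcohol.

Step 9
Reactants: 16 silylated γ-lactone
Product: 18 2-(benzyloxy)-6-[(tert-butyldiphenylsilyloxy)methyl]-N-methoxy-N,5,5-trimethyl-1-[(triethylsilyloxy)methyl]cyclohexane-1-carboxamide, via C6 hydroxy Weinreb amide 17 (not isolated)
Conditions: MeNH(OMe)·HCl, AlMe3, CH2Cl2, 0 → 40 °C; then t-BuPh2SiCl, imidazole, DMF, 25 °C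
Reagents that add atoms: N,O-dimethylhydroxylamine hydrochloride, CNOC.Cl; tert-butyl(chloro)diphenylsilane, CC(C)(C)[Si](Cl)(c1ccccc1)c1ccccc1
Why: Aluminium amide aminolysis of the strained lactone gives the Weinreb amide at C9 and frees only C6–OH, which is silylated at once so that relactonisation cannot occur.

Step 10
Reactants: 18 Weinreb amide
Product: 20 2-(benzyloxy)-6-[(tert-butyldiphenylsilyloxy)methyl]-1-(hydroxymethyl)-5,5-dimethylcyclohexane-1-carbaldehyde, via C20 silyl ether aldehyde 19 (not isolated)
Conditions: i-Bu2AlH, THF, −78 °C; then AcOH/THF/H2O (3:1:1), 25 °C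
Reagents that add atoms: none
Why: Hydride addition to the Weinreb amide stops at the chelated hemiaminal and gives the non-enolisable C9 aldehyde on work-up, and aqueous acetic acid then cleaves the triethylsilyl ether selectively beside the tert-butyldiphenylsilyl ether.

Step 11
Reactants: 20 hydroxy aldehyde
Product: 22 4-acetyl-7-(benzyloxy)-11-[(tert-butyldiphenylsilyloxy)methyl]-10,10-dimethyl-2-oxaspiro[5.5]undec-4-en-3-one, via C20 acetoacetate 21 (not isolated)
Conditions: diketene, DMAP (cat.), CH2Cl2, −20 → 0 °C; then ethylenediammonium diacetate (cat.), 4 Å sieves, 25 °C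
Reagents that add atoms: diketene, C=C1CC(=O)O1
Why: O-Acetoacetylation of C20–OH followed by amine-salt-catalysed intramolecular Knoevenagel condensation with the C9 aldehyde closes the six-membered spirolactone and fixes the C8=C9 geometry with the lactone carbonyl cis to C10.

Step 12
Reactants: 22 alkylidene β-keto lactone; 23 buta-1,3-diene
Product: 24 cis-fused Diels–Alder adduct (8-acetyl spirolactone with C12=C13)
Conditions: buta-1,3-diene (excess), ZnCl2, CH2Cl2, sealed tube, 0 → 25 °C
Reagents that add atoms: none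
Why: The chelated alkylidene β-keto lactone is a doubly activated dienophile in a Diels–Alder reaction; the diene should add suprafacially to the C8=C9 face on the C1 side, away from the C5 side shielded by the C6 silyl ether and the C4 methyl groups, which sets C9 (H toward C5) and quaternary C8 (acetyl cis to H9) together.

Step 13
Reactants: 24 Diels–Alder adduct
Product: 26 1-benzyloxy-6-silyloxy-15-oxo spirolactone with bicyclo[3.2.1]octene rings C and D (C11=C12), via trimethylsilyl enol ether 25 (not isolated)
Conditions: Me3SiOTf, Et3N, CH2Cl2, 0 °C; then Pd(OAc)2 (1.1 equiv), MeCN, 25 °C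
Reagents that add atoms: none
Why: Kende-type palladium-mediated cycloalkenylation: the enol silane of the methyl ketone (C8 is quaternary, so only C16 can enolise) gives a palladium enolate that adds 5-exo across C12=C13, and β-hydride elimination toward C11 (the bridgehead C13–H cannot eliminate) leaves the bicyclo[3.2.1]octenone, C13 being set by the bridge that must span the acetyl-bearing face of ring C.

Step 14
Reactants: 26 bicyclo[3.2.1]octenone benzyl ether
Product: 27 saturated 15-ketone with free C1 hydroxyl
Conditions: H2 (3 atm), Pd(OH)2/C, EtOAc/EtOH, 25 °C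
Reagents that add atoms: none
Why: Heterogeneous hydrogenation saturates the disubstituted C11=C12 alkene and hydrogenolyses the benzyl ether in one operation, while ketone, lactone and silyl ether are inert.

Step 15
Reactants: 27 C1 alcohol
Product: 28 1,15-diketone
Conditions: Dess–Martin periodinane, CH2Cl2, 25 °C
Reagents that add atoms: none
Why: Dess–Martin oxidation converts the hindered secondary alcohol to the C1 ketone under non-basic conditions, and the quaternary C10 rules out β-elimination of the C20 acyloxy group.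

Step 16
Reactants: 28 1,15-diketone
Product: 30 ring A enone (C2=C3) with 15-ketone, via bis(trimethylsilyl enol ether) 29 (not isolated)
Conditions: Me3SiOTf, Et3N, CH2Cl2, 0 °C; then Pd(OAc)2 (1.2 equiv), MeCN, 25 °C; 1 M HCl/THF work-up
Reagents that add atoms: none
Why: Saegusa–Ito oxidation: both ketones are silylated, but only the ring A palladium enolate has a β-hydrogen that can eliminate (the C15 enolate would need a bridgehead alkene at C13), so dehydrogenation is confined to C2–C3 and the C15 enol ether is hydrolysed back on work-up.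

Step 17
Reactants: 30 ring A enone
Product: 32 C6 tert-butyldiphenylsilyl ether of the target, via C15 trimethylsilyl enol ether 31 (not isolated)
Conditions: Me3SiOTf, Et3N, CH2Cl2, 0 °C; then 37% aq. HCHO, Yb(OTf)3 (10 mol%), THF, 25 °C
Reagents that add atoms: formaldehyde, C=O
Why: Lanthanide triflate-catalysed Mukaiyama aldol with aqueous formaldehyde on the only enol silane that can form (the ring A enone has no enolisable hydrogen); formaldehyde should attack C16 from the exo face, away from the C11–C12 bridge, giving the exo hydroxymethyl epimer, which is also the thermodynamically preferred one.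

Step 18
Reactants: 32 silyl-protected target
Product: 33 CNP0505075.1
Conditions: HF·pyridine, pyridine/THF, 0 → 25 °C
Reagents that add atoms: none
Why: Fluoride cleavage of the silyl ether under mildly acidic buffering avoids retro-aldol or dehydration of the β-hydroxy ketone and retro-Claisen opening of the β-keto lactone.

**Compound list**

1 | 4,4-dimethylcyclohexanone | CC1(C)CCC(=O)CC1 | starting material
2 | dimethyl carbonate | COC(=O)OC | starting material
3 | methyl 5,5-dimethyl-2-oxocyclohexane-1-carboxylate (racemic) | COC(=O)C1CC(C)(C)CCC1=O | intermediate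
4 | 5-methyl-2-(2-phenylpropan-2-yl)cyclohexan-1-ol, enantiopure 8-phenylmenthol (drawn without its configuration, here and in its esters) | CC1CCC(C(C1)O)C(C)(C)c1ccccc1 | starting material
5 | 8-phenylmenthyl 5,5-dimethyl-2-oxocyclohexane-1-carboxylate (α-epimers) | CC1CCC(C(C1)OC(=O)C1CC(C)(C)CCC1=O)C(C)(C)c1ccccc1 | intermediate
6 | 1-(phenylselanyl) derivative of 5 | CC1CCC(C(C1)OC(=O)C1([Se]c2ccccc2)CC(C)(C)CCC1=O)C(C)(C)c1ccccc1 | intermediate
7 | selenoxide of 6 | CC1CCC(C(C1)OC(=O)C1([Se](=O)c2ccccc2)CC(C)(C)CCC1=O)C(C)(C)c1ccccc1 | intermediate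
8 | 8-phenylmenthyl 3,3-dimethyl-6-oxocyclohex-1-ene-1-carboxylate (key-step precursor) | CC1CCC(C(C1)OC(=O)C1=CC(C)(C)CCC1=O)C(C)(C)c1ccccc1 | intermediate
9 | acetylene | C#C | starting material
10 | 8-phenylmenthyl (1S,6R)-5,5-dimethyl-2-oxobicyclo[4.2.0]oct-7-ene-1-carboxylate (key-step product, cis-fused) | CC1CCC(C(C1)OC(=O)[C@@]12C=C[C@@H]1C(C)(C)CCC2=O)C(C)(C)c1ccccc1 | intermediate
11 | 8-phenylmenthyl (1S,2R,6R)-2-hydroxy-5,5-dimethylbicyclo[4.2.0]oct-7-ene-1-carboxylate | CC1CCC(C(C1)OC(=O)[C@@]12C=C[C@@H]1C(C)(C)CC[C@H]2O)C(C)(C)c1ccccc1 | intermediate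
12 | 8-phenylmenthyl (1S,2R,6R)-2-(benzyloxy)-5,5-dimethylbicyclo[4.2.0]oct-7-ene-1-carboxylate | CC1CCC(C(C1)OC(=O)[C@@]12C=C[C@@H]1C(C)(C)CC[C@H]2OCc2ccccc2)C(C)(C)c1ccccc1 | intermediate
13 | ozonide (1,2,4-trioxolane across C6 and C20) of 12 | CC1CCC(C(C1)OC(=O)[C@@]12C3OC(OO3)[C@@H]1C(C)(C)CC[C@H]2OCc2ccccc2)C(C)(C)c1ccccc1 | intermediate
14 | 8-phenylmenthyl 2-(benzyloxy)-1,6-bis(hydroxymethyl)-5,5-dimethylcyclohexane-1-carboxylate (C6 and C20 hydroxymethyls cis) | CC1CCC(C(C1)OC(=O)[C@@]1(CO)[C@H](CO)C(C)(C)CC[C@H]1OCc1ccccc1)C(C)(C)c1ccccc1 | intermediate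
15 | trans-fused 7-(benzyloxy)-7a-(hydroxymethyl)-4,4-dimethylhexahydro-2-benzofuran-1(3H)-one (lactone C9(=O)–O–C6; free C20–OH) | O=C1OC[C@@H]2C(C)(C)CC[C@@H](OCc3ccccc3)[C@@]12CO | intermediate
16 | C20 triethylsilyl ether of 15 | O=C1OC[C@@H]2C(C)(C)CC[C@@H](OCc3ccccc3)[C@@]12CO[Si](CC)(CC)CC | intermediate
17 | 2-(benzyloxy)-6-(hydroxymethyl)-N-methoxy-N,5,5-trimethyl-1-[(triethylsilyloxy)methyl]cyclohexane-1-carboxamide | CON(C)C(=O)[C@@]1(CO[Si](CC)(CC)CC)[C@H](CO)C(C)(C)CC[C@H]1OCc1ccccc1 | intermediate
18 | C6 tert-butyldiphenylsilyl ether of 17 | CON(C)C(=O)[C@@]1(CO[Si](CC)(CC)CC)[C@H](CO[Si](c2ccccc2)(c2ccccc2)C(C)(C)C)C(C)(C)CC[C@H]1OCc1ccccc1 | intermediate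
19 | 2-(benzyloxy)-6-[(tert-butyldiphenylsilyloxy)methyl]-5,5-dimethyl-1-[(triethylsilyloxy)methyl]cyclohexane-1-carbaldehyde | O=C[C@@]1(CO[Si](CC)(CC)CC)[C@H](CO[Si](c2ccccc2)(c2ccccc2)C(C)(C)C)C(C)(C)CC[C@H]1OCc1ccccc1 | intermediate
20 | 2-(benzyloxy)-6-[(tert-butyldiphenylsilyloxy)methyl]-1-(hydroxymethyl)-5,5-dimethylcyclohexane-1-carbaldehyde | O=C[C@@]1(CO)[C@H](CO[Si](c2ccccc2)(c2ccccc2)C(C)(C)C)C(C)(C)CC[C@H]1OCc1ccccc1 | intermediate
21 | C20 acetoacetate of 20 | CC(=O)CC(=O)OC[C@]1(C=O)[C@H](CO[Si](c2ccccc2)(c2ccccc2)C(C)(C)C)C(C)(C)CC[C@H]1OCc1ccccc1 | intermediate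
22 | 4-acetyl-7-(benzyloxy)-11-[(tert-butyldiphenylsilyloxy)methyl]-10,10-dimethyl-2-oxaspiro[5.5]undec-4-en-3-one (C8=C9 alkylidene β-keto spirolactone) | CC(=O)C1=C[C@@]2(COC1=O)[C@H](CO[Si](c3ccccc3)(c3ccccc3)C(C)(C)C)C(C)(C)CC[C@H]2OCc2ccccc2 | intermediate
23 | buta-1,3-diene | C=CC=C | starting material
24 | Diels–Alder adduct: spirolactone cis-fused to a cyclohexene ring C (C12=C13), 8-acetyl cis to H9, C11 and C14 on the C1 side | CC(=O)[C@]12CC=CC[C@H]1[C@@]1(COC2=O)[C@H](CO[Si](c3ccccc3)(c3ccccc3)C(C)(C)C)C(C)(C)CC[C@H]1OCc1ccccc1 | intermediate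
25 | trimethylsilyl enol ether (C15=C16) of 24 | C=C(O[Si](C)(C)C)[C@]12CC=CC[C@H]1[C@@]1(COC2=O)[C@H](CO[Si](c3ccccc3)(c3ccccc3)C(C)(C)C)C(C)(C)CC[C@H]1OCc1ccccc1 | intermediate
26 | tetracyclic 15-ketone with C11=C12, C1 benzyl ether, C6 tert-butyldiphenylsilyl ether | CC1(C)CC[C@@H](OCc5ccccc5)[C@]2(COC(=O)[C@@]34C[C@@H](C=C[C@H]32)CC4=O)[C@@H]1CO[Si](c1ccccc1)(c1ccccc1)C(C)(C)C | intermediate
27 | saturated tetracyclic 15-ketone with free C1 hydroxyl | CC1(C)CC[C@@H](O)[C@]2(COC(=O)[C@@]34C[C@@H](CC[C@H]32)CC4=O)[C@@H]1CO[Si](c1ccccc1)(c1ccccc1)C(C)(C)C | intermediate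
28 | tetracyclic 1,15-diketone | CC1(C)CCC(=O)[C@]2(COC(=O)[C@@]34C[C@@H](CC[C@H]32)CC4=O)[C@@H]1CO[Si](c1ccccc1)(c1ccccc1)C(C)(C)C | intermediate
29 | bis(trimethylsilyl enol ether) (C1=C2 and C15=C16) of 28 | CC1(C)CC=C(O[Si](C)(C)C)[C@]2(COC(=O)[C@@]34C[C@@H](CC[C@H]32)C=C4O[Si](C)(C)C)[C@@H]1CO[Si](c1ccccc1)(c1ccccc1)C(C)(C)C | intermediate
30 | 1-oxo-2-ene 15-ketone, C6 silyl ether | CC1(C)C=CC(=O)[C@]2(COC(=O)[C@@]34C[C@@H](CC[C@H]32)CC4=O)[C@@H]1CO[Si](c1ccccc1)(c1ccccc1)C(C)(C)C | intermediate
31 | C15 trimethylsilyl enol ether of 30 | CC1(C)C=CC(=O)[C@]2(COC(=O)[C@@]34C[C@@H](CC[C@H]32)C=C4O[Si](C)(C)C)[C@@H]1CO[Si](c1ccccc1)(c1ccccc1)C(C)(C)C | intermediate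
32 | C6 tert-butyldiphenylsilyl ether of the target | CC1(C)C=CC(=O)[C@]2(COC(=O)[C@@]34C[C@@H](CC[C@H]32)[C@H](CO)C4=O)[C@@H]1CO[Si](c1ccccc1)(c1ccccc1)C(C)(C)C | intermediate
33 | CNP0505075.1 | CC1(C)C=CC(=O)[C@]2(COC(=O)[C@@]34C[C@@H](CC[C@H]32)[C@H](CO)C4=O)[C@@H]1CO | target

**Step count.** Total: 18 steps. Longest linear sequence: 18 steps (one linear sequence from 1).

**Steps most likely to fail**

Step 4. Facial induction by the auxiliary may be poor, and at the low stationary acetylene concentration the lumiketone rearrangement of the enone and a secondary 1,3-acyl shift of the product may compete. The fallback sets out from 8, which would be irradiated with (Z)-1,2-dichloroethene as cosolvent to give the photostable cis-fused dichlorocyclobutane adduct F1. Its diastereomers would be separated, and activated Zn dust in refluxing EtOH would remove both chlorines to give the cyclobutene, returning to the route at 10.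

Step 12. Cycloaddition at C9, which sits next to the quaternary C10, may be sluggish, and face selectivity may be incomplete. The fallback sets out from 22, which would be heated in toluene with the more nucleophilic 2-(trimethylsilyloxy)buta-1,3-diene to give the silyl enol ether adduct F2 (C12–OSiMe3, C12=C13). CsF and PhNTf2 in DME would convert it to the enol triflate F3, and Pd(OAc)2/PPh3 with HCO2H and Et3N in DMF would reduce the triflate to the C12=C13 alkene, returning at 24.

Step 13. Carbopalladation may take place at C12 instead of C13 (bicyclo[2.2.2]octane closure), or the enol silane may be lost by protodesilylation without cyclisation. The fallback sets out from 24 and runs as follows: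
- The enol silane 25 would be brominated with N-bromosuccinimide at −78 °C to the bromomethyl ketone F4.
- NaBH4 with CeCl3·7H2O at −40 °C would give the bromohydrin F5.
- Bu3SnH with AIBN in benzene at 80 °C would generate the primary C16 radical, which should close 5-exo onto C13 to give the saturated C15 alcohol F6.
- Hydrogenolysis over Pd(OH)2/C would give the C1,C15-diol F7.
- Dess–Martin periodinane would oxidise both alcohols, returning at 28.

**Further compounds**

F1 | step 4 | cis-fused 7,8-dichloro analogue of 10, 8-phenylmenthyl 7,8-dichloro-5,5-dimethyl-2-oxobicyclo[4.2.0]octane-1-carboxylate (chlorine epimers) | CC1CCC(C(C1)OC(=O)[C@@]12C(Cl)C(Cl)[C@@H]1C(C)(C)CCC2=O)C(C)(C)c1ccccc1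
F2 | step 12 | 12-(trimethylsilyloxy) analogue of 24 (silyl enol ether C12=C13) | CC(=O)[C@]12CC=C(O[Si](C)(C)C)C[C@H]1[C@@]1(COC2=O)[C@H](CO[Si](c3ccccc3)(c3ccccc3)C(C)(C)C)C(C)(C)CC[C@H]1OCc1ccccc1
F3 | step 12 | C12 enol triflate corresponding to F2 | CC(=O)[C@]12CC=C(OS(=O)(=O)C(F)(F)F)C[C@H]1[C@@]1(COC2=O)[C@H](CO[Si](c3ccccc3)(c3ccccc3)C(C)(C)C)C(C)(C)CC[C@H]1OCc1ccccc1
F4 | step 13 | 16-bromo derivative of 24 (bromomethyl ketone) | BrCC(=O)[C@]12CC=CC[C@H]1[C@@]1(COC2=O)[C@H](CO[Si](c3ccccc3)(c3ccccc3)C(C)(C)C)C(C)(C)CC[C@H]1OCc1ccccc1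
F5 | step 13 | C15 bromohydrin from F4 (C15 epimers) | BrCC(O)[C@]12CC=CC[C@H]1[C@@]1(COC2=O)[C@H](CO[Si](c3ccccc3)(c3ccccc3)C(C)(C)C)C(C)(C)CC[C@H]1OCc1ccccc1
F6 | step 13 | saturated tetracyclic C15 alcohol with C1 benzyl ether (C15 epimers) | CC1(C)CC[C@@H](OCc5ccccc5)[C@]2(COC(=O)[C@@]34C[C@@H](CC[C@H]32)CC4O)[C@@H]1CO[Si](c1ccccc1)(c1ccccc1)C(C)(C)C
F7 | step 13 | saturated tetracyclic C1,C15-diol (C15 epimers) | CC1(C)CC[C@@H](O)[C@]2(COC(=O)[C@@]34C[C@@H](CC[C@H]32)CC4O)[C@@H]1CO[Si](c1ccccc1)(c1ccccc1)C(C)(C)C
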